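**Plan**

- Retrosynthesis (germacrane numbering): cut the C8 ester, then the lactone C–O bond together with the C6–C7 bond of the ten-membered ring, then the C7=C11 acrylate unit, then the C8–C9 bond, and last the furanone bonds O–C3 and C1–C10.
- Enabling feature: in the 3(2H)-furanone ring, the ring O and the methyl-bearing quaternary C10 (with exocyclic C9) are the hydroxyl O, Cα and carboxyl C of lactic acid (an O,C-1,2-dinucleophile). Ring C1(=O), C2H and enol-ether C3 are a 2-ynoate (a 1,3-dielectrophile).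
- Forward: the furanone ring is made first, from a hex-4-en-2-ynoate and the cis-tert-butyl dioxolanone of (R)-lactic acid; this temporary ring leaves as pivalaldehyde in the same flask. The C9–C8–C7 chain is then grown, and the ten-membered carbocycle and the γ-lactone are closed together by an intramolecular allylchromium addition; the side-chain ester comes last.
- Stereochemistry: C10 is bought with (R)-lactic acid and relayed through the acetal carbon. C8 and C9 come from a D-proline anti-aldol, and C6 and C7 are set in the ring closure under control of C8. The 4Z alkene comes from a Z-vinyl iodide and the E side-chain alkene from a thermodynamic allylic acetate shift.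
- Remark: the PMB-protected glycolaldehyde used in step 7 is taken as a catalogue compound.

Key step: step 5

**Route**

Step 1
Reactants: 1 but-2-yn-1-ol
Product: 2 (Z)-3-iodobut-2-en-1-ol
Conditions: NaAlH2(OCH2CH2OMe)2 (Red-Al), THF, 0 °C to rt; EtOAc; then iodine, THF, −78 to 0 °C
Reagents that add atoms: iodine, II
Why: Hydroxyl-directed trans-hydroalumination of the propargylic alcohol puts aluminium on the distal alkyne carbon, and iodinolysis with retention should give the Z-vinyl iodide that later becomes the 4Z ring alkene (hydroalumination–iodination).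

Step 2
Reactants: 2 (Z)-3-iodobut-2-en-1-ol
Product: 3 (Z)-tert-butyl[(3-iodobut-2-en-1-yl)oxy]dimethylsilane
Conditions: TBSCl, imidazole, CH2Cl2, 0 °C to rt
Reagents that add atoms: tert-butyldimethylsilyl chloride, CC(C)(C)[Si](C)(C)Cl
Why: Routine silylation of the primary allylic alcohol masks the future C6 oxygen against the enolate chemistry of step 5 (silyl ether protection).

Step 3
Reactants: 3 (Z)-tert-butyl[(3-iodobut-2-en-1-yl)oxy]dimethylsilane; 4 methyl propiolate
Product: 5 methyl (Z)-6-[(tert-butyldimethylsilyl)oxy]-4-methylhex-4-en-2-ynoate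
Conditions: Pd(PPh3)2Cl2 (3 mol %), CuI (6 mol %), K2CO3, THF, rt to 40 °C, slow addition of 4
Reagents that add atoms: none
Why: Sonogashira coupling of a vinyl iodide proceeds with retention of alkene geometry, and the carbonate base avoids amine conjugate addition to the propiolate.

Step 4
Reactants: 6 (R)-lactic acid; 7 pivalaldehyde
Product: 8 (2R,5R)-2-tert-butyl-5-methyl-1,3-dioxolan-4-one
Conditions: p-TsOH·H2O (cat.), H2SO4 (cat.), pentane, reflux with azeotropic removal of water; crystallization from pentane/Et2O at −78 °C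
Reagents that add atoms: none
Why: Acid-catalysed acetalization under thermodynamic control should favour the cis dioxolanone, whose new acetal stereocentre stores the lactic acid chirality for the next step (self-regeneration of stereocentres).

Step 5
Reactants: 8 (2R,5R)-2-tert-butyl-5-methyl-1,3-dioxolan-4-one; 5 methyl (Z)-6-[(tert-butyldimethylsilyl)oxy]-4-methylhex-4-en-2-ynoate
Product: 11 methyl (2S)-5-[(2Z)-4-[(tert-butyldimethylsilyl)oxy]but-2-en-2-yl]-2-methyl-3-oxo-2,3-dihydrofuran-2-carboxylate, via C-acylated dioxolanone 9 (not isolated), via hydroxy ynone ester 10 (not isolated)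
Conditions: LiN(iPr)2 (LDA, 1.1 equiv), THF, −78 °C; then 5 (0.9 equiv), −78 °C, 1 h; warm to 0 °C, 2 h; AcOH, pH 7 buffer
Reagents that add atoms: none
Why: Proposed new method: the lithium enolate of 8 is C-acylated at the ester carbonyl of ynoate 5 (Claisen condensation) to give 9; the lithium methoxide expelled in that step opens the acylal-type lactone of 9 with loss of pivalaldehyde, and the tertiary alkoxide of 10 so released adds to the ynone, so that the C–C bond to the quaternary carbon and the ring O–C(enol ether) bond arise in one flask. The closest known reaction types are the base-mediated annulation of α-hydroxy esters with alkynoates (oxygen analogue of the Fiesselmann condensation), alkylation and aldol reactions of this dioxolanone enolate, and base-induced cyclization of α'-hydroxy ynones to 3(2H)-furanones; the merger with an ester as both acyl donor and internal trigger is new. Only the furanone ring is closed, by 5-endo-dig attack of oxygen on the ynone β-carbon, while the temporary dioxolanone ring is opened. The quaternary stereocentre is controlled by the tert-butyl-bearing acetal carbon, since the acyl group enters the enolate face trans to tert-butyl and so replaces the original hydrogen of (R)-lactic acid with retention. The step needs 1,2- rather than 1,4-addition of the enolate to 5 and no over-addition to 9; the hard lithium enolate at −78 °C, the β-carbon of 5 shielded by the methyl-branched alkenyl group, the unhindered ester carbonyl next to an sp carbon, and a chelated lithium hemiketal that collapses only after the enolate is consumed should secure this.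

Step 6
Reactants: 11 methyl (2S)-5-[(2Z)-4-[(tert-butyldimethylsilyl)oxy]but-2-en-2-yl]-2-methyl-3-oxo-2,3-dihydrofuran-2-carboxylate
Product: 12 (2R)-5-[(2Z)-4-[(tert-butyldimethylsilyl)oxy]but-2-en-2-yl]-2-methyl-3-oxo-2,3-dihydrofuran-2-carbaldehyde
Conditions: iBu2AlH (DIBAL-H, 1.1 equiv), CH2Cl2, −90 to −78 °C; MeOH, then aqueous Rochelle salt; used at once
Reagents that add atoms: none
Why: Partial DIBAL reduction of the α-alkoxy, α-acyl-activated ester should stop at the chelated aluminium hemiacetal at low temperature, while the cross-conjugated vinylogous-ester carbonyl of the furanone is the less electrophilic site.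

Step 7
Reactants: 12 (2R)-5-[(2Z)-4-[(tert-butyldimethylsilyl)oxy]but-2-en-2-yl]-2-methyl-3-oxo-2,3-dihydrofuran-2-carbaldehyde; 13 2-[(4-methoxybenzyl)oxy]acetaldehyde
Product: 14 (2R,3S)-3-[(2R)-5-[(2Z)-4-[(tert-butyldimethylsilyl)oxy]but-2-en-2-yl]-2-methyl-3-oxo-2,3-dihydrofuran-2-yl]-3-hydroxy-2-[(4-methoxybenzyl)oxy]propanal
Conditions: D-proline (20 mol %), DMF, 4 °C, 13 (2 equiv) added over 24 h by syringe pump
Reagents that add atoms: none
Why: Proline-catalysed direct cross-aldol reaction: the E-enamine of donor 13 adds to the non-enolizable, inductively activated aldehyde 12 through the carboxylic-acid hydrogen-bonded transition state, which should give the anti α-alkoxy-β-hydroxy aldehyde with both new centres (C8, C9) set by the D-catalyst.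

Step 8
Reactants: 14 (2R,3S)-3-[(2R)-5-[(2Z)-4-[(tert-butyldimethylsilyl)oxy]but-2-en-2-yl]-2-methyl-3-oxo-2,3-dihydrofuran-2-yl]-3-hydroxy-2-[(4-methoxybenzyl)oxy]propanal
Product: 15 (2R,3S)-3-[(tert-butyldimethylsilyl)oxy]-3-[(2R)-5-[(2Z)-4-[(tert-butyldimethylsilyl)oxy]but-2-en-2-yl]-2-methyl-3-oxo-2,3-dihydrofuran-2-yl]-2-[(4-methoxybenzyl)oxy]propanal
Conditions: TBSOTf, 2,6-lutidine, CH2Cl2, −78 to −40 °C
Reagents that add atoms: tert-butyldimethylsilyl triflate, CC(C)(C)[Si](C)(C)OS(=O)(=O)C(F)(F)F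
Why: Silyl triflate silylation of the hindered carbinol under non-nucleophilic base blocks both retro-aldol pathways of the β-hydroxy carbonyl array and is too cold to enolize the aldehyde.

Step 9
Reactants: 15 (2R,3S)-3-[(tert-butyldimethylsilyl)oxy]-3-[(2R)-5-[(2Z)-4-[(tert-butyldimethylsilyl)oxy]but-2-en-2-yl]-2-methyl-3-oxo-2,3-dihydrofuran-2-yl]-2-[(4-methoxybenzyl)oxy]propanal; 16 methyl acrylate
Product: 17 methyl (4S,5S)-5-[(tert-butyldimethylsilyl)oxy]-5-[(2R)-5-[(2Z)-4-[(tert-butyldimethylsilyl)oxy]but-2-en-2-yl]-2-methyl-3-oxo-2,3-dihydrofuran-2-yl]-3-hydroxy-4-[(4-methoxybenzyl)oxy]-2-methylidenepentanoate (both C3 epimers)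
Conditions: DABCO (1 equiv), methyl acrylate (10 equiv), 1,4-dioxane, rt, 2–4 d
Reagents that add atoms: none
Why: Morita–Baylis–Hillman reaction of an α-alkoxy aldehyde, which is activated enough to react under mild amine catalysis; the new carbinol centre is removed in the next step, so its configuration does not matter.

Step 10
Reactants: 17 methyl (4S,5S)-5-[(tert-butyldimethylsilyl)oxy]-5-[(2R)-5-[(2Z)-4-[(tert-butyldimethylsilyl)oxy]but-2-en-2-yl]-2-methyl-3-oxo-2,3-dihydrofuran-2-yl]-3-hydroxy-4-[(4-methoxybenzyl)oxy]-2-methylidenepentanoate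
Product: 18 methyl (2Z,4S,5S)-2-(bromomethyl)-5-[(tert-butyldimethylsilyl)oxy]-5-[(2R)-5-[(2Z)-4-[(tert-butyldimethylsilyl)oxy]but-2-en-2-yl]-2-methyl-3-oxo-2,3-dihydrofuran-2-yl]-4-[(4-methoxybenzyl)oxy]pent-2-enoate
Conditions: NBS, Me2S, CH2Cl2, −20 °C to rt
Reagents that add atoms: N-bromosuccinimide, O=C1CCC(=O)N1Br
Why: Activation of the allylic alcohol as its alkoxysulfonium salt and SN2' attack of bromide should give the thermodynamically preferred Z-2-(bromomethyl)enoate (allylic transposition bromination of a Morita–Baylis–Hillman adduct).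

Step 11
Reactants: 18 methyl (2Z,4S,5S)-2-(bromomethyl)-5-[(tert-butyldimethylsilyl)oxy]-5-[(2R)-5-[(2Z)-4-[(tert-butyldimethylsilyl)oxy]but-2-en-2-yl]-2-methyl-3-oxo-2,3-dihydrofuran-2-yl]-4-[(4-methoxybenzyl)oxy]pent-2-enoate
Product: 19 methyl (2Z,4S,5S)-2-(bromomethyl)-5-[(tert-butyldimethylsilyl)oxy]-5-[(2R)-5-[(2Z)-4-hydroxybut-2-en-2-yl]-2-methyl-3-oxo-2,3-dihydrofuran-2-yl]-4-[(4-methoxybenzyl)oxy]pent-2-enoate
Conditions: HF·pyridine, pyridine, THF, 0 °C
Reagents that add atoms: none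
Why: Buffered fluoride desilylation should remove the unhindered primary allylic silyl ether much faster than the secondary one next to the quaternary carbon, and it leaves the allylic bromide untouched (selective silyl ether cleavage).

Step 12
Reactants: 19 methyl (2Z,4S,5S)-2-(bromomethyl)-5-[(tert-butyldimethylsilyl)oxy]-5-[(2R)-5-[(2Z)-4-hydroxybut-2-en-2-yl]-2-methyl-3-oxo-2,3-dihydrofuran-2-yl]-4-[(4-methoxybenzyl)oxy]pent-2-enoate
Product: 20 methyl (2Z,4S,5S)-2-(bromomethyl)-5-[(tert-butyldimethylsilyl)oxy]-4-[(4-methoxybenzyl)oxy]-5-[(2R)-2-methyl-3-oxo-5-[(2Z)-4-oxobut-2-en-2-yl]-2,3-dihydrofuran-2-yl]pent-2-enoate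
Conditions: Dess–Martin periodinane, NaHCO3, CH2Cl2, 0 °C; used directly
Reagents that add atoms: none
Why: Buffered Dess–Martin oxidation of the allylic alcohol is neutral and fast enough to keep the Z-enal from isomerizing before the ring closure.

Step 13
Reactants: 20 methyl (2Z,4S,5S)-2-(bromomethyl)-5-[(tert-butyldimethylsilyl)oxy]-4-[(4-methoxybenzyl)oxy]-5-[(2R)-2-methyl-3-oxo-5-[(2Z)-4-oxobut-2-en-2-yl]-2,3-dihydrofuran-2-yl]pent-2-enoate
Product: 22 (6R,7S,8S,9S,10R)-9-[(tert-butyldimethylsilyl)oxy]-8-[(4-methoxybenzyl)oxy]-1-oxo-3,10-epoxygermacra-2,4Z,11(13)-trien-12,6-olide, via open hydroxy ester 21 (not isolated)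
Conditions: CrCl2 (8 equiv), THF, rt, 20 added over 8 h (final 2 mM); aqueous NH4Cl; then p-TsOH·H2O (10 mol %), CH2Cl2, rt
Reagents that add atoms: none
Why: Intramolecular Nozaki–Hiyama-type Barbier allylation: the allylchromium from the bromide adds through its γ-carbon to the enal in a closed chair transition state with both chain ends pseudo-equatorial (anti, hence the 6,7-trans lactone), on the allyl face that allylic 1,3-strain leaves open opposite the bulky C9 branch (hence 7S relative to 8S), and the hydroxy ester then lactonizes under acid catalysis.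

Step 14
Reactants: 22 (6R,7S,8S,9S,10R)-9-[(tert-butyldimethylsilyl)oxy]-8-[(4-methoxybenzyl)oxy]-1-oxo-3,10-epoxygermacra-2,4Z,11(13)-trien-12,6-olide
Product: 23 (6R,7R,8S,9S,10R)-9-[(tert-butyldimethylsilyl)oxy]-8-hydroxy-1-oxo-3,10-epoxygermacra-2,4Z,11(13)-trien-12,6-olide
Conditions: DDQ, CH2Cl2/pH 7 buffer (10:1), 0 °C to rt
Reagents that add atoms: none
Why: Oxidative cleavage of the p-methoxybenzyl ether by DDQ is neutral and spares the electron-poor dienone, the methylene lactone and the silyl ether.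

Step 15
Reactants: 24 tert-butyl acrylate; 25 acetaldehyde
Product: 26 tert-butyl 3-hydroxy-2-methylidenebutanoate (racemic)
Conditions: DABCO (0.3 equiv), neat, sealed vessel, rt, 5 d
Reagents that add atoms: none
Why: Morita–Baylis–Hillman reaction assembles all carbons of the side-chain acid; the racemic carbinol centre is erased in the next step.

Step 16
Reactants: 26 tert-butyl 3-hydroxy-2-methylidenebutanoate
Product: 28 tert-butyl (E)-2-(acetoxymethyl)but-2-enoate, via secondary acetate 27 (not isolated)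
Conditions: Ac2O, Et3N, DMAP (5 mol %), CH2Cl2, 0 °C; then DABCO (0.3 equiv), THF, 65 °C
Reagents that add atoms: acetic anhydride, CC(=O)OC(C)=O
Why: Acetylation followed by amine-catalysed SN2'/SN2' 1,3-transposition of the acetate should funnel to the thermodynamically favoured trisubstituted E-enoate with the primary acetate (allylic acetate rearrangement).

Step 17
Reactants: 28 tert-butyl (E)-2-(acetoxymethyl)but-2-enoate
Product: 29 (E)-2-(acetoxymethyl)but-2-enoic acid
Conditions: TFA/CH2Cl2 (1:4), 0 °C to rt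
Reagents that add atoms: none
Why: Acidolysis of the tert-butyl ester frees the acid without touching the allylic acetate or the alkene geometry (tert-butyl ester cleavage).

Step 18
Reactants: 23 (6R,7R,8S,9S,10R)-9-[(tert-butyldimethylsilyl)oxy]-8-hydroxy-1-oxo-3,10-epoxygermacra-2,4Z,11(13)-trien-12,6-olide; 29 (E)-2-(acetoxymethyl)but-2-enoic acid
Product: 30 (6R,7S,8S,9S,10R)-8-{[(E)-2-(acetoxymethyl)but-2-enoyl]oxy}-9-[(tert-butyldimethylsilyl)oxy]-1-oxo-3,10-epoxygermacra-2,4Z,11(13)-trien-12,6-olide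
Conditions: DCC (1.5 equiv), DMAP (0.2 equiv), CH2Cl2, 0 °C to rt
Reagents that add atoms: none
Why: Steglich esterification acylates the only free hydroxyl under near-neutral conditions, with DMAP kept catalytic and cold so that it does not attack the allylic acetate of the acid.

Step 19
Reactants: 30 (6R,7S,8S,9S,10R)-8-{[(E)-2-(acetoxymethyl)but-2-enoyl]oxy}-9-[(tert-butyldimethylsilyl)oxy]-1-oxo-3,10-epoxygermacra-2,4Z,11(13)-trien-12,6-olide
Product: 31 (6R,7S,8S,9S,10R)-8-{[(E)-2-(acetoxymethyl)but-2-enoyl]oxy}-9-hydroxy-1-oxo-3,10-epoxygermacra-2,4Z,11(13)-trien-12,6-olide (CNP0231561.1)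
Conditions: HF·pyridine (excess), THF, 0 °C to rt
Reagents that add atoms: none
Why: Acidic fluoride desilylation frees the C9 hydroxyl without the base that would trigger retro-aldol cleavage of the β-hydroxy ketone or 8-to-9 acyl migration (silyl ether cleavage).

**Compound list**

1 | but-2-yn-1-ol | CC#CCO | starting material
2 | (Z)-3-iodobut-2-en-1-ol | C/C(I)=C/CO | intermediate
3 | (Z)-tert-butyl[(3-iodobut-2-en-1-yl)oxy]dimethylsilane | C/C(I)=C/CO[Si](C)(C)C(C)(C)C | intermediate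
4 | methyl propiolate | C#CC(=O)OC | starting material
5 | methyl (Z)-6-[(tert-butyldimethylsilyl)oxy]-4-methylhex-4-en-2-ynoate | C/C(C#CC(=O)OC)=C/CO[Si](C)(C)C(C)(C)C | intermediate
6 | (R)-lactic acid | C[C@@H](O)C(=O)O | starting material
7 | pivalaldehyde | CC(C)(C)C=O | starting material
8 | (2R,5R)-2-tert-butyl-5-methyl-1,3-dioxolan-4-one | C[C@H]1O[C@@H](C(C)(C)C)OC1=O | intermediate
9 | (2R,5S)-2-tert-butyl-5-[(4Z)-6-[(tert-butyldimethylsilyl)oxy]-4-methylhex-4-en-2-ynoyl]-5-methyl-1,3-dioxolan-4-one | C[C@@]1(C(=O)C#C/C(C)=C\CO[Si](C)(C)C(C)(C)C)O[C@@H](C(C)(C)C)OC1=O | intermediate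
10 | methyl (2S,6Z)-8-[(tert-butyldimethylsilyl)oxy]-2-hydroxy-2,6-dimethyl-3-oxooct-6-en-4-ynoate (formed as its lithium alkoxide) | C/C(C#CC(=O)[C@](C)(O)C(=O)OC)=C/CO[Si](C)(C)C(C)(C)C | intermediate
11 | methyl (2S)-5-[(2Z)-4-[(tert-butyldimethylsilyl)oxy]but-2-en-2-yl]-2-methyl-3-oxo-2,3-dihydrofuran-2-carboxylate | C/C(=C/CO[Si](C)(C)C(C)(C)C)C1=CC(=O)[C@](C)(O1)C(=O)OC | intermediate
12 | (2R)-5-[(2Z)-4-[(tert-butyldimethylsilyl)oxy]but-2-en-2-yl]-2-methyl-3-oxo-2,3-dihydrofuran-2-carbaldehyde | C/C(=C/CO[Si](C)(C)C(C)(C)C)C1=CC(=O)[C@](C)(O1)C=O | intermediate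
13 | 2-[(4-methoxybenzyl)oxy]acetaldehyde | COc1ccc(COCC=O)cc1 | starting material
14 | (2R,3S)-3-[(2R)-5-[(2Z)-4-[(tert-butyldimethylsilyl)oxy]but-2-en-2-yl]-2-methyl-3-oxo-2,3-dihydrofuran-2-yl]-3-hydroxy-2-[(4-methoxybenzyl)oxy]propanal | C/C(=C/CO[Si](C)(C)C(C)(C)C)C1=CC(=O)[C@](C)(O1)[C@@H](O)[C@@H](OCc2ccc(OC)cc2)C=O | intermediate
15 | (2R,3S)-3-[(tert-butyldimethylsilyl)oxy]-3-[(2R)-5-[(2Z)-4-[(tert-butyldimethylsilyl)oxy]but-2-en-2-yl]-2-methyl-3-oxo-2,3-dihydrofuran-2-yl]-2-[(4-methoxybenzyl)oxy]propanal | C/C(=C/CO[Si](C)(C)C(C)(C)C)C1=CC(=O)[C@](C)(O1)[C@@H](O[Si](C)(C)C(C)(C)C)[C@@H](OCc2ccc(OC)cc2)C=O | intermediate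
16 | methyl acrylate | C=CC(=O)OC | starting material
17 | methyl (4S,5S)-5-[(tert-butyldimethylsilyl)oxy]-5-[(2R)-5-[(2Z)-4-[(tert-butyldimethylsilyl)oxy]but-2-en-2-yl]-2-methyl-3-oxo-2,3-dihydrofuran-2-yl]-3-hydroxy-4-[(4-methoxybenzyl)oxy]-2-methylidenepentanoate | C/C(=C/CO[Si](C)(C)C(C)(C)C)C1=CC(=O)[C@](C)(O1)[C@@H](O[Si](C)(C)C(C)(C)C)[C@@H](OCc2ccc(OC)cc2)C(O)C(=C)C(=O)OC | intermediate
18 | methyl (2Z,4S,5S)-2-(bromomethyl)-5-[(tert-butyldimethylsilyl)oxy]-5-[(2R)-5-[(2Z)-4-[(tert-butyldimethylsilyl)oxy]but-2-en-2-yl]-2-methyl-3-oxo-2,3-dihydrofuran-2-yl]-4-[(4-methoxybenzyl)oxy]pent-2-enoate | C/C(=C/CO[Si](C)(C)C(C)(C)C)C1=CC(=O)[C@](C)(O1)[C@@H](O[Si](C)(C)C(C)(C)C)[C@@H](OCc2ccc(OC)cc2)/C=C(\CBr)C(=O)OC | intermediate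
19 | methyl (2Z,4S,5S)-2-(bromomethyl)-5-[(tert-butyldimethylsilyl)oxy]-5-[(2R)-5-[(2Z)-4-hydroxybut-2-en-2-yl]-2-methyl-3-oxo-2,3-dihydrofuran-2-yl]-4-[(4-methoxybenzyl)oxy]pent-2-enoate | C/C(=C/CO)C1=CC(=O)[C@](C)(O1)[C@@H](O[Si](C)(C)C(C)(C)C)[C@@H](OCc2ccc(OC)cc2)/C=C(\CBr)C(=O)OC | intermediate
20 | methyl (2Z,4S,5S)-2-(bromomethyl)-5-[(tert-butyldimethylsilyl)oxy]-4-[(4-methoxybenzyl)oxy]-5-[(2R)-2-methyl-3-oxo-5-[(2Z)-4-oxobut-2-en-2-yl]-2,3-dihydrofuran-2-yl]pent-2-enoate | C/C(=C/C=O)C1=CC(=O)[C@](C)(O1)[C@@H](O[Si](C)(C)C(C)(C)C)[C@@H](OCc2ccc(OC)cc2)/C=C(\CBr)C(=O)OC | intermediate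
21 | methyl (6R,7S,8S,9S,10R)-9-[(tert-butyldimethylsilyl)oxy]-6-hydroxy-8-[(4-methoxybenzyl)oxy]-1-oxo-3,10-epoxygermacra-2,4Z,11(13)-trien-12-oate | C=C(C(=O)OC)[C@H]1[C@H](O)/C=C(/C)C2=CC(=O)[C@](C)(O2)[C@@H](O[Si](C)(C)C(C)(C)C)[C@H]1OCc3ccc(OC)cc3 | intermediate
22 | (6R,7S,8S,9S,10R)-9-[(tert-butyldimethylsilyl)oxy]-8-[(4-methoxybenzyl)oxy]-1-oxo-3,10-epoxygermacra-2,4Z,11(13)-trien-12,6-olide | C=C1C(=O)O[C@@H]2/C=C(/C)C3=CC(=O)[C@](C)(O3)[C@@H](O[Si](C)(C)C(C)(C)C)[C@@H](OCc4ccc(OC)cc4)[C@@H]12 | intermediate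
23 | (6R,7R,8S,9S,10R)-9-[(tert-butyldimethylsilyl)oxy]-8-hydroxy-1-oxo-3,10-epoxygermacra-2,4Z,11(13)-trien-12,6-olide | C=C1C(=O)O[C@@H]2/C=C(/C)C3=CC(=O)[C@](C)(O3)[C@@H](O[Si](C)(C)C(C)(C)C)[C@@H](O)[C@@H]12 | intermediate
24 | tert-butyl acrylate | C=CC(=O)OC(C)(C)C | starting material
25 | acetaldehyde | CC=O | starting material
26 | tert-butyl 3-hydroxy-2-methylidenebutanoate | CC(O)C(=C)C(=O)OC(C)(C)C | intermediate
27 | tert-butyl 3-acetoxy-2-methylidenebutanoate | CC(OC(C)=O)C(=C)C(=O)OC(C)(C)C | intermediate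
28 | tert-butyl (E)-2-(acetoxymethyl)but-2-enoate | C/C=C(/C(=O)OC(C)(C)C)COC(C)=O | intermediate
29 | (E)-2-(acetoxymethyl)but-2-enoic acid | C/C=C(/C(=O)O)COC(C)=O | intermediate
30 | (6R,7S,8S,9S,10R)-8-{[(E)-2-(acetoxymethyl)but-2-enoyl]oxy}-9-[(tert-butyldimethylsilyl)oxy]-1-oxo-3,10-epoxygermacra-2,4Z,11(13)-trien-12,6-olide | C=C1C(=O)O[C@@H]2/C=C(/C)C3=CC(=O)[C@](C)(O3)[C@@H](O[Si](C)(C)C(C)(C)C)[C@@H](OC(=O)/C(=C/C)COC(C)=O)[C@@H]12 | intermediate
31 | (6R,7S,8S,9S,10R)-8-{[(E)-2-(acetoxymethyl)but-2-enoyl]oxy}-9-hydroxy-1-oxo-3,10-epoxygermacra-2,4Z,11(13)-trien-12,6-olide (CNP0231561.1) | C=C1C(=O)O[C@@H]2/C=C(/C)C3=CC(=O)[C@](C)(O3)[C@@H](O)[C@@H](OC(=O)/C(=C/C)COC(C)=O)[C@@H]12 | target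

**Step count and risks**

Total step count: 19. Longest linear sequence: 15 steps (steps 1–3, 5–14, 18 and 19, from but-2-yn-1-ol).

Steps most likely to fail:

1. Step 5 (proposed new method). The enolate may add to the ynoate in conjugate fashion instead of at the ester carbonyl, may add a second time to the ynone, or may decompose before the cascade is complete. The fallback uses known reactions and separates the two bond formations; it sets out from 3 and 8. Sonogashira coupling of 3 with propargyl alcohol (Pd(PPh3)2Cl2, CuI, Et3N) should give (Z)-6-[(tert-butyldimethylsilyl)oxy]-4-methylhex-4-en-2-yn-1-ol F1, and MnO2 oxidation should give (Z)-6-[(tert-butyldimethylsilyl)oxy]-4-methylhex-4-en-2-ynal F2. Aldol addition of the lithium enolate of 8 (LDA, THF, −78 °C) to F2, which can only occur at the carbonyl and again trans to tert-butyl, should give the carbinol (2R,5S)-2-tert-butyl-5-[(4Z)-6-[(tert-butyldimethylsilyl)oxy]-1-hydroxy-4-methylhex-4-en-2-yn-1-yl]-5-methyl-1,3-dioxolan-4-one F3 (both carbinol epimers serve). Dess–Martin oxidation then gives ynone 9, now isolated, and NaOMe in MeOH at 0 °C opens the dioxolanone and cyclizes the alkoxide. The fallback comes back to the route at 11.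

2. Step 13. Oligomerization, reduction or pinacol coupling of the enal by excess divalent chromium, Z-to-E isomerization of the enal under the Lewis-acidic trivalent chromium salts, or loss of the allylic bromide in steps 11 and 12 may erode the ring closure. The fallback avoids the bromide and generates the allyl metal catalytically; it sets out from 17. Acetylation (Ac2O, pyridine) should give methyl (4S,5S)-3-acetoxy-5-[(tert-butyldimethylsilyl)oxy]-5-[(2R)-5-[(2Z)-4-[(tert-butyldimethylsilyl)oxy]but-2-en-2-yl]-2-methyl-3-oxo-2,3-dihydrofuran-2-yl]-4-[(4-methoxybenzyl)oxy]-2-methylidenepentanoate F4. HF·pyridine should give the primary alcohol methyl (4S,5S)-3-acetoxy-5-[(tert-butyldimethylsilyl)oxy]-5-[(2R)-5-[(2Z)-4-hydroxybut-2-en-2-yl]-2-methyl-3-oxo-2,3-dihydrofuran-2-yl]-4-[(4-methoxybenzyl)oxy]-2-methylidenepentanoate F5, and Dess–Martin oxidation the enal methyl (4S,5S)-3-acetoxy-5-[(tert-butyldimethylsilyl)oxy]-4-[(4-methoxybenzyl)oxy]-5-[(2R)-2-methyl-3-oxo-5-[(2Z)-4-oxobut-2-en-2-yl]-2,3-dihydrofuran-2-yl]-2-methylidenepentanoate F6. Palladium-catalysed umpolung allylation at high dilution (Pd(PPh3)4, Et2Zn, THF; π-allylpalladium to allylzinc, closed transition state) should give hydroxy ester 21, and acid-catalysed lactonization as in the main route follows. The fallback comes back to the route at 22.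

3. Step 6. The hydride may attack the furanone carbonyl in competition with the ester, or reduce the ester past the aldehyde stage. The fallback avoids hydride reagents; it sets out from 11. Trans-thioesterification with Me3Al/EtSH should give S-ethyl (2S)-5-[(2Z)-4-[(tert-butyldimethylsilyl)oxy]but-2-en-2-yl]-2-methyl-3-oxo-2,3-dihydrofuran-2-carbothioate F7. Fukuyama reduction (Et3SiH, Pd/C, acetone), which is selective for thioesters over ketones and esters, should give the aldehyde. The fallback comes back to the route at 12.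

**Further compounds**

F1 | step 5 | (Z)-6-[(tert-butyldimethylsilyl)oxy]-4-methylhex-4-en-2-yn-1-ol | C/C(C#CCO)=C/CO[Si](C)(C)C(C)(C)C
F2 | step 5 | (Z)-6-[(tert-butyldimethylsilyl)oxy]-4-methylhex-4-en-2-ynal | C/C(C#CC=O)=C/CO[Si](C)(C)C(C)(C)C
F3 | step 5 | (2R,5S)-2-tert-butyl-5-[(4Z)-6-[(tert-butyldimethylsilyl)oxy]-1-hydroxy-4-methylhex-4-en-2-yn-1-yl]-5-methyl-1,3-dioxolan-4-one | C[C@@]1(C(O)C#C/C(C)=C\CO[Si](C)(C)C(C)(C)C)O[C@@H](C(C)(C)C)OC1=O
F4 | step 13 | methyl (4S,5S)-3-acetoxy-5-[(tert-butyldimethylsilyl)oxy]-5-[(2R)-5-[(2Z)-4-[(tert-butyldimethylsilyl)oxy]but-2-en-2-yl]-2-methyl-3-oxo-2,3-dihydrofuran-2-yl]-4-[(4-methoxybenzyl)oxy]-2-methylidenepentanoate | C/C(=C/CO[Si](C)(C)C(C)(C)C)C1=CC(=O)[C@](C)(O1)[C@@H](O[Si](C)(C)C(C)(C)C)[C@@H](OCc2ccc(OC)cc2)C(OC(C)=O)C(=C)C(=O)OC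
F5 | step 13 | methyl (4S,5S)-3-acetoxy-5-[(tert-butyldimethylsilyl)oxy]-5-[(2R)-5-[(2Z)-4-hydroxybut-2-en-2-yl]-2-methyl-3-oxo-2,3-dihydrofuran-2-yl]-4-[(4-methoxybenzyl)oxy]-2-methylidenepentanoate | C/C(=C/CO)C1=CC(=O)[C@](C)(O1)[C@@H](O[Si](C)(C)C(C)(C)C)[C@@H](OCc2ccc(OC)cc2)C(OC(C)=O)C(=C)C(=O)OC
F6 | step 13 | methyl (4S,5S)-3-acetoxy-5-[(tert-butyldimethylsilyl)oxy]-4-[(4-methoxybenzyl)oxy]-5-[(2R)-2-methyl-3-oxo-5-[(2Z)-4-oxobut-2-en-2-yl]-2,3-dihydrofuran-2-yl]-2-methylidenepentanoate | C/C(=C/C=O)C1=CC(=O)[C@](C)(O1)[C@@H](O[Si](C)(C)C(C)(C)C)[C@@H](OCc2ccc(OC)cc2)C(OC(C)=O)C(=C)C(=O)OC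
F7 | step 6 | S-ethyl (2S)-5-[(2Z)-4-[(tert-butyldimethylsilyl)oxy]but-2-en-2-yl]-2-methyl-3-oxo-2,3-dihydrofuran-2-carbothioate | C/C(=C/CO[Si](C)(C)C(C)(C)C)C1=CC(=O)[C@](C)(O1)C(=O)SCC
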